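## The problem

CNP0151143.1 is a trans-fused hydroazulene. A cyclopentane (C1, C2, C3, C3a, C8a) and a cycloheptane (C3a, C4, C5, C6, C7, C8, C8a) share the bond between the methyl-bearing quaternary carbon C3a and the methine C8a; C5 carries an acetate, C6 a methylidene group, and C1 the chain C1'(OH)(CH3)–C2'H2–C3'H2–C4'H(OAc)–C5'(CH3)=CH2 (β is the face of the C3a methyl, α the opposite face). Six stereocentres must be set: C1 (chain β), C3a, C5 (acetate α) and C8a (hydrogen α) on the bicycle, and C1' (S) and C4' (S) on the chain. C1 can come from the chiral pool and can direct C1' by 1,2-induction; C3a, once present, can direct C5 and the face of any chemistry at C8 and C8a; C4' is 1,4-remote from every other centre and needs a reagent or a separate fragment. The hard spots are the quaternary C3a next to a trans ring-fusion hydrogen, and the C1 substituent, which is cis to C8 on the neighbouring carbon and so must not equilibrate next to a carbonyl group. The two allylic acetates, the exocyclic methylidene, the isopropenyl group and a tertiary alcohol 1,4 to an allylic C–O bond (dehydration or oxolane closure under acid) forbid harsh late conditions, so these groups appear last. The enabling feature is the C3a–C8a bond itself: it joins a quaternary carbon to a CH, so it can be made by a 1,2-shift of C3a from C8 to C8a in a decalin where C3a is still bonded to C8. That decalin, ring A (C1, C2, C3, C3a, C8, C8a) fused to ring B (C3a, C4, C5, C6, C7, C8), is the Robinson annulation product of dihydrocarvone and methyl vinyl ketone, so carvone supplies C1, its three-carbon arm and the absolute configuration.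

## Retrosynthesis

**Endgame (32 ⇒ 31 ⇒ 30 ⇒ 29 ⇒ 28).** The two acetyl C–O bonds and the C6=CH2 bond are cut first. Target 32 comes from triol 31 by acylation of the two secondary alcohols, 31 from silyl ether 30, and the methylidene of 30 from ketone 29 by Wittig reaction. Ketone 29 is kept as a dioxolane (28) until then. Making C6=CH2 earlier is excluded: the cis-hydroxylation needs a single alkene in the molecule, and a free C6 ketone would sit β to the C8 oxygen (retro-aldol, 1,3-diketone after the key step). The forward steps must only be mild to the chain.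

**C1'–C2' (28 ⇒ 22 + 27).** The tertiary carbinol is disconnected to methyl ketone 22 and Grignard reagent 27 (from bromide 26). In the Felkin–Anh model C8a is the large substituent on C1, and the nucleophile passes the C1 hydrogen, which gives 1'S. The neighbouring cuts are worse: C2'–C3' would need a β-oxygenated carbanion; C1–C1' would have to create two adjacent centres intermolecularly; adding methyl to the chain ketone would, by the same facial preference, give 1'R. The cut removes eight carbons and C4'. It asks for a non-basic organometallic so that the ketone is not enolised at C1.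

**Fragment (26 ⇒ 25 ⇒ 24 ⇒ 23).** C4' cannot be controlled from the ring, so it is set by reagent on the achiral homoprenyl bromide 23: Shi epoxidation to 24, then base-induced opening to the isopropenyl carbinol 25, which keeps the C4'–O bond, and silylation to 26. Doing the same oxidation after coupling would put an epoxide 1,4 to the free tertiary alcohol (oxolane formation).

**C8 carbonyl and arm unmasking (22 ⇒ 21 ⇒ 20 ⇒ 19).** The ketone left at C8 by the key step is not in the target. It is removed through tosylhydrazone 20 to give 21. The unhindered side-arm dioxolane is then hydrolysed in preference to the C6 dioxolane, which is deactivated by the neighbouring silyloxy group, giving 22.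

**Key disconnection (19 ⇒ 18).** The C3a–C8a bond of hydroazulenone 19 is traced back to the C3a–C8 bond of the cis-decalin hydroxy mesylate 18. A single 1,2-shift contracts ring A and expands ring B. It is stereospecific (inversion at C8a, retention at C3a), so a β-mesylate gives the trans fusion, and the quaternary centre is not made in this step but carried through it. The forward reaction needs the mesylate equatorial on ring A, so that C8–C3a rather than C8–C7 is antiperiplanar to it. In that chair–chair form the C3a methyl (on ring A) and the bulky C5 silyloxy group are equatorial as well, and the price is an axial C1 arm.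

**cis-Diol (18 ⇒ 17 ⇒ 14).** The C8–O and C8a–O bonds must both lie on the methyl face. Osmylation of alkene 14 would attack the open α face and lead to the cis-fused hydroazulene. The Woodward cis-hydroxylation delivers both oxygens to the face opposite the initial iodonium ion, and only the secondary hydroxyl of 17 is mesylated.

**Alkene placement and C5 oxygen (14 ⇒ 12 ⇒ 11 ⇒ 10 ⇒ 9).** Ketalisation of enone 12 moves the double bond to C8=C8a, exactly where the diol is needed, and masks the acetyl arm in the same step. The acetyl arm comes from ozonolysis of the isopropenyl group of 11, which must be gone before the iodine chemistry. The C5 oxygen is put in earlier still (10, then silyl ether 11), on the rigid octalone 9: C5 is its only α' position and the axial C3a methyl blocks the β face. The tert-butyldiphenylsilyl ether is chosen because it has to outlast two acidic steps.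

**Ring B and C3a (9 ⇒ 7 ⇒ 2 + 4 ⇒ 1).** Cutting C7=C8 and C3a–C4 (Robinson annulation) leads to (5S)-dihydrocarvone 2 and methyl vinyl ketone 4, with diketone 7 between. The substrate alone would add the enone cis to the isopropenyl group, so the Michael step runs through the chiral imine of (S)-1-phenylethylamine 3. Compound 2 is one reduction from (S)-carvone 1.

## Roads not taken

**Alternative 1:** oxidopyrylium (5+2) cycloaddition. The cut is C3a–C8a together with C4–C5. Acetoxypyranone A1, which already carries the whole protected chain on C1 and a 3-methylbut-3-enyl tether, would lose acetate to a 3-oxidopyrylium; the tethered 1,1-disubstituted alkene would add across C8a and C5 to give the oxygen-bridged tricycle A2. Merits: both rings, the quaternary C3a and the C5–O bond arise in one step, and the route is more convergent and shorter to the bicycle than the chosen one. Weak points for this target: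
- The C1 and C1' centres would have to be built on an open chain, without a ring to direct C1'.
- The face of the cycloaddition rests on the single C1 centre of the tether.
- The bridge must be cut at C8a α to the ketone, which passes through an enolate whose protonation, not the cycloaddition, sets the ring fusion.
- The C8 ketone must still be removed.
- C6 ends as a methyl on an endocyclic C6=C7 enone, so the exocyclic methylidene needs a contra-thermodynamic alkene shift.

The alternative wins on step count. The chosen plan offers instead a stereospecific origin for C8a, a C6 ketone at the right carbon for methylenation, and a side chain added to a finished, directing ring.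

**Alternative 2:** divinylcyclopropane rearrangement. The cut is C3a–C4, with C6–C8 present as a cyclopropane bond. cis-Divinylcyclopropane A3 (silyloxyvinyl on C6, 2-methylcyclopentenyl on C8) would rearrange on warming through the boat transition state to the bicyclic diene A4. Merits: a stereospecific pericyclic step, no oxygen to remove at C8, and a C5 silyl enol ether suited to α-methylenation at C6 followed by carbonyl reduction; for the C5/C6 allylic acetate motif this road is more direct than the chosen one. Weak points:
- The terminus C3a becomes quaternary in the bond-forming event and its methyl points inward over the cyclopropane methylene in the boat, a substitution pattern that slows such rearrangements and opens the way to cis–trans isomerisation of the cyclopropane.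
- The cyclopropane configuration must be matched to the remote C1 centre to give the right C3a.
- C8a is not set: the C8=C8a alkene must be hydrogenated with trans selectivity in the presence of other alkenes.
- C5 would be fixed by reduction on a flexible seven-membered enone.

The chosen plan offers instead a quaternary centre formed by a well-behaved Michael addition, C5 set on a rigid octalone, and C8a fixed by the shift itself.

**Alternative 3:** ketyl–enoate reductive coupling. The cut is C1–C1'. SmI2 would reduce methyl ketone A6 to a ketyl that adds to C1 of cyclopentene ester A5; protonation at C8a and lactonisation onto the C8 ester would give lactone A7. Merits: the congested C1–C1' bond, the tertiary carbinol and the cis relation of chain and C8 are formed in one step with the complete chain, which is more direct for C1/C1' than unmasking a ketone and adding a Grignard reagent. Weak points: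
- The coupling is intermolecular, and the ketyl face (C1') has no cyclic control.
- The lactone carbon C8 must later be reduced to a methylene while the C1'–O bond is kept.
- The seven-membered ring is still missing: C6, C7 and the methylidene carbon must be added and the ring closed between C8 and C5.
- C5 would be set late on a flexible ring.

The chosen plan makes both rings and C8a in one operation and leaves only functional-group work afterwards.

Key step: step 10

Assumption: the (S)-1-phenylethylamine auxiliary is taken to direct as in the parent 2-methylcyclohexanone case and to override the opposite, weaker preference of the C1 substituent.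

## Route

Step 1
Reactants: 1 (S)-(+)-carvone
Product: 2 (5S)-dihydrocarvone (C2 epimers)
Conditions: Zn dust, KOH, EtOH–H2O, reflux
Reagents that add atoms: none
Why: Dissolving-metal conjugate reduction of the enone; the isolated isopropenyl group is not reduced, and the C2 mixture is irrelevant because C2 is planarised in step 2.

Step 2
Reactants: 2 (5S)-dihydrocarvone; 3 (S)-1-phenylethylamine; 4 methyl vinyl ketone
Product: 7 (2R,5S)-2-methyl-2-(3-oxobutyl)-5-(prop-1-en-2-yl)cyclohexan-1-one, via ketimine 5 (not isolated), via Michael adduct ketimine 6 (not isolated)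
Conditions: 3, TsOH (cat.), toluene, reflux, Dean–Stark; then 4, THF, 40 °C; then 10% aq. AcOH, rt
Reagents that add atoms: methyl vinyl ketone (4), C=CC(C)=O; water, O
Why: Auxiliary-controlled Michael addition of a chiral imine through its more substituted secondary enamine tautomer: the enone is attacked on the enamine face away from the phenyl group, which for the (S)-amine gives the (R)-quaternary carbon (target C3a) with the new chain trans to the isopropenyl group. Reagent control is needed because the substrate alone prefers the other face; hydrolysis returns the auxiliary.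

Step 3
Reactants: 7 (2R,5S)-2-methyl-2-(3-oxobutyl)-5-(prop-1-en-2-yl)cyclohexan-1-one
Product: 9 (4aR,7S)-4a-methyl-7-(prop-1-en-2-yl)-4,4a,5,6,7,8-hexahydronaphthalen-2(3H)-one, via cis-ketol 8 (not isolated)
Conditions: NaOMe, MeOH, 60 °C
Reagents that add atoms: none
Why: Intramolecular aldol condensation that completes the Robinson annulation (aldol to the cis-ketol, then E1cB dehydration); no stereocentre is created in the product and neither C1 nor C3a can enolise.

Step 4
Reactants: 9 (4aR,7S)-octalone
Product: 10 (3S,4aR,7S)-3-hydroxy-4a-methyl-7-(prop-1-en-2-yl)-4,4a,5,6,7,8-hexahydronaphthalen-2(3H)-one (target labels: 5α-OH)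
Conditions: KN(SiMe3)2, THF, −78 °C; then 2-(phenylsulfonyl)-3-phenyloxaziridine (Davis oxaziridine), −78 °C
Reagents that add atoms: 2-(phenylsulfonyl)-3-phenyloxaziridine, O=S(=O)(c1ccccc1)N1OC1c1ccccc1
Why: Kinetic deprotonation at the only α' position (C5) gives the cross-conjugated enolate, which the N-sulfonyloxaziridine hydroxylates. The axial C3a methyl shields the β face of C5, so oxygen enters α and equatorial, which is also the more stable epimer of this epimerisable centre.

Step 5
Reactants: 10 hydroxy enone
Product: 11 (3S,4aR,7S)-3-[(tert-butyldiphenylsilyl)oxy]-4a-methyl-7-(prop-1-en-2-yl)-4,4a,5,6,7,8-hexahydronaphthalen-2(3H)-one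
Conditions: TBDPSCl, imidazole, DMF, rt
Reagents that add atoms: tert-butyl(chloro)diphenylsilane, CC(C)(C)[Si](Cl)(c1ccccc1)c1ccccc1
Why: Standard silylation of a secondary alcohol; the tert-butyldiphenylsilyl (TBDPS) ether is chosen because it must survive the acidic ketalisation of step 7 and the aqueous acid of step 18.

Step 6
Reactants: 11 silyloxy enone
Product: 12 (3S,4aR,7S)-7-acetyl-3-[(tert-butyldiphenylsilyl)oxy]-4a-methyl-4,4a,5,6,7,8-hexahydronaphthalen-2(3H)-one
Conditions: O3, CH2Cl2–MeOH, −78 °C (Sudan Red 7B end point); then Me2S, −78 °C → rt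
Reagents that add atoms: ozone, [O-][O+]=O
Why: Chemoselective ozonolysis: ozone is electrophilic and cleaves the electron-rich 1,1-disubstituted alkene much faster than the electron-poor enone double bond. C1, now α to a ketone, bears an equatorial acetyl group, so any enolisation returns the same isomer.

Step 7
Reactants: 12 acetyl enone; 13 ethylene glycol
Product: 14 bis-dioxolane alkene (C6 and C1' ethylene ketals; double bond at C8=C8a; 5α-OTBDPS; C1 arm β)
Conditions: 13, TsOH·H2O (cat.), benzene, reflux, Dean–Stark
Reagents that add atoms: ethylene glycol (13), OCCO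
Why: Acid-catalysed ketalisation of both ketones with water removal. As with other 3-keto-4-ene systems, the enone ketalises with migration of the double bond to the β,γ position (C8=C8a), the thermodynamic outcome; C1 and C5 stay in their more stable equatorial arrangements.

Step 8
Reactants: 14 bis-dioxolane alkene
Product: 17 cis-diol (8β,8aβ-dihydroxy cis-decalin; C6 and C1' dioxolanes; 5α-OTBDPS), via trans-iodo acetate 15 (not isolated), via cis-hydroxy acetate 16 (not isolated)
Conditions: I2, AgOAc, AcOH, rt; then H2O (1.5 equiv), 45 °C; then K2CO3 (cat.), MeOH, rt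
Reagents that add atoms: silver acetate, CC(=O)[O-].[Ag+]
Why: Woodward cis-hydroxylation: the iodonium ion forms on the α face away from the C3a methyl, acetate opens it trans-diaxially at C8a, and silver-assisted loss of the tertiary iodide at C8 with acetate participation gives the β-acetoxonium ion, which water opens to the cis-hydroxy acetate. Both oxygens thus end on the methyl face, the opposite of osmylation. Because the iodide to be ionised is tertiary, gentle warming should suffice and spare the dioxolanes; methanolysis then frees the diol.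

Step 9
Reactants: 17 cis-diol
Product: 18 hydroxy mesylate (8β-hydroxy-8aβ-methanesulfonyloxy cis-decalin; C6 and C1' dioxolanes; 5α-OTBDPS)
Conditions: MsCl, pyridine, DMAP (cat.), CH2Cl2, 0 °C
Reagents that add atoms: methanesulfonyl chloride, CS(=O)(=O)Cl
Why: Selective sulfonylation of the secondary C8a hydroxyl; the tertiary C8 hydroxyl does not react under pyridine conditions, and the cis relationship rules out epoxide closure.

Step 10
Reactants: 18 hydroxy mesylate
Product: 19 trans-fused hydroazulen-8-one (1β-(2-methyl-1,3-dioxolan-2-yl); 3aβ-methyl; 8aα-H; 5α-OTBDPS; C6 dioxolane)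
Conditions: Et3Al (2.5 equiv), CH2Cl2, −78 → −20 °C
Reagents that add atoms: none
Why: Et3Al turns the tertiary C8 hydroxyl into a diethylaluminium alkoxide and, as a Lewis acid, loosens the C8a mesylate; as the sulfonate leaves, the C8–C3a σ bond, antiperiplanar to C8a–O when the mesylate is equatorial on ring A, shifts to C8a while the C8 oxygen closes to the ketone (concerted semipinacol 1,2-alkyl shift). The closest known reaction type is the pinacol-type rearrangement of 2-hydroxy sulfonates under trialkylaluminium or base, long used for decalin-to-hydroazulene ring contraction–expansion. No ring is closed by cyclisation: the five-membered ring comes from contraction of ring A (C3a–C8a made, C3a–C8 lost) and the seven-membered ring from the matching expansion of ring B, both in the same suprafacial shift. The only new stereocentre, C8a, is set by inversion at the migration terminus, so the β-mesylate dictates an α-hydrogen and the trans fusion; C3a migrates with retention, and C1 and C5 are untouched. The selectivity needed is migration of C3a and not of the C7 methylene, and it depends on which chair–chair conformer reacts. The productive conformer has mesylate, C3a methyl (on ring A) and the C5 silyloxy group equatorial, whereas the other would place mesylate and methyl 1,3-diaxial and the silyloxy group axial against C3; in addition the aluminium alkoxide can bridge to a dioxolane oxygen of the axial C1 arm, and a quaternary carbon migrates better than a methylene. Low temperature and the absence of base should keep the new C8a–H (α to the ketone) and the β-keto ketal intact.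

Step 11
Reactants: 19 hydroazulen-8-one
Product: 20 C8 p-toluenesulfonylhydrazone of 19
Conditions: TsNHNH2, EtOH, 60 °C
Reagents that add atoms: p-toluenesulfonyl hydrazide, Cc1ccc(cc1)S(=O)(=O)NN
Why: Condensation of the ketone with the sulfonyl hydrazide under neutral conditions (first stage of a Caglioti-type deoxygenation); no acid is added, so that the dioxolanes and the C8a centre next to the carbonyl are not disturbed.

Step 12
Reactants: 20 tosylhydrazone
Product: 21 8-deoxo bis-dioxolane (trans-fused decahydroazulene; C8 methylene; otherwise as 19)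
Conditions: catecholborane, CHCl3, 0 °C → rt; then NaOAc·3H2O, reflux
Reagents that add atoms: none
Why: Hydride transfer from catecholborane to the C=N bond, then acetate-induced loss of sulfinate gives an alkyl diazene that extrudes nitrogen and leaves the C8 methylene (mild Caglioti reduction); after this step C8a can no longer epimerise.

Step 13
Reactants: 21 bis-dioxolane
Product: 22 methyl ketone (1β-acetyl-3aβ-methyl-5α-OTBDPS-decahydroazulen-6-one 6-ethylene ketal; 8aα-H)
Conditions: PPTS (cat.), acetone–H2O, rt
Reagents that add atoms: water, O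
Why: Selective ketal hydrolysis: the unhindered side-arm dioxolane ionises readily, whereas the C6 dioxolane is deactivated by the inductive effect and bulk of the adjacent silyloxy group. The near-neutral medium also avoids enolisation of the new acetyl group, whose C1 centre (cis to C8) must not epimerise.

Step 14
Reactants: 23 5-bromo-2-methylpent-2-ene
Product: 24 (S)-3-(2-bromoethyl)-2,2-dimethyloxirane
Conditions: L-fructose-derived Shi ketone (1,2:4,5-di-O-isopropylidene-β-L-erythro-2,3-hexodiulo-2,6-pyranose, 30 mol%), KHSO5 (as Oxone), K2CO3, Bu4NHSO4 (cat.), MeCN–dimethoxymethane–aq. buffer (pH 10.5), 0 °C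
Reagents that add atoms: potassium peroxymonosulfate, [K+].[O-]S(=O)(=O)OO
Why: Shi asymmetric epoxidation of a trisubstituted alkene by the chiral dioxirane through a spiro transition state. The L-fructose-derived catalyst is chosen because the common D-fructose-derived one gives the R epoxide with this olefin type, so C4' is set S by the reagent.

Step 15
Reactants: 24 (S)-epoxide
Product: 25 (S)-5-bromo-2-methylpent-1-en-3-ol
Conditions: Et2AlCl, lithium 2,2,6,6-tetramethylpiperidide, toluene, 0 °C
Reagents that add atoms: none
Why: Isomerisation of a trisubstituted epoxide to an allylic alcohol by the bulky aluminium amide: syn removal of a methyl proton with cleavage of the tertiary C–O bond. The C4'–O bond is not touched, so the S configuration is kept and the isopropenyl carbinol forms regioselectively.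

Step 16
Reactants: 25 (S)-allylic alcohol
Product: 26 (S)-[(5-bromo-2-methylpent-1-en-3-yl)oxy](tert-butyl)dimethylsilane
Conditions: TBSCl, imidazole, DMF, rt
Reagents that add atoms: tert-butyl(chloro)dimethylsilane, CC(C)(C)[Si](C)(C)Cl
Why: Standard silylation of the secondary allylic alcohol to protect it during Grignard formation and addition.

Step 17
Reactants: 22 methyl ketone; 26 (S)-bromide
Product: 28 tertiary alcohol (1'S,4'S chain attached; 1'-OH; 4'-OTBS; 5α-OTBDPS; C6 dioxolane), via Grignard reagent 27 (not isolated)
Conditions: 26, Mg, THF, 40 °C; then 22, CeCl3 (anhydrous), THF, −78 → 0 °C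
Reagents that add atoms: none
Why: Grignard addition to a methyl ketone promoted by CeCl3, which favours addition over enolisation and so protects C1. Under Felkin–Anh control, with C8a as the large α-substituent and the nucleophile passing the C1 hydrogen, the 1'S carbinol should form; C4' arrives with the fragment.

Step 18
Reactants: 28 tertiary alcohol
Product: 29 keto diol (C6 ketone; 1'-OH; 4'-OH; 5α-OTBDPS)
Conditions: 1 M aq. HCl, THF, rt
Reagents that add atoms: water, O
Why: Acid hydrolysis of the remaining dioxolane, which needs stronger acid than step 13 because of the α-silyloxy group. The same medium removes the allylic tert-butyldimethylsilyl ether while the TBDPS ether stays, and at room temperature the tertiary and allylic alcohols should not ionise.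

Step 19
Reactants: 29 keto diol
Product: 30 methylidene diol (C6=CH2; 1'-OH; 4'-OH; 5α-OTBDPS)
Conditions: Ph3PCH3Br, KOtBu, THF, 0 °C → rt (excess ylide)
Reagents that add atoms: methyltriphenylphosphonium bromide, C[P+](c1ccccc1)(c1ccccc1)c1ccccc1.[Br-]
Why: Wittig methylenation with excess non-stabilised ylide (the two hydroxyls are carried as alkoxides); such ylides add to hindered α-alkoxy ketones at low temperature faster than they enolise them, so C5 should be kept.

Step 20
Reactants: 30 methylidene diol
Product: 31 triol (5α,1',4'-trihydroxy; C6=CH2)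
Conditions: Bu4NF, THF, rt → 40 °C
Reagents that add atoms: none
Why: Fluoride-induced cleavage of the silyl ether, driven by Si–F bond formation; no stereocentre is affected.

Step 21
Reactants: 31 triol
Product: 32 CNP0151143.1
Conditions: Ac2O (2.5 equiv), pyridine, DMAP (cat.), CH2Cl2, 0 °C → rt
Reagents that add atoms: acetic anhydride, CC(=O)OC(C)=O
Why: Acylation of the two secondary allylic alcohols under nucleophilic catalysis; the tertiary C1' hydroxyl is too hindered to react at this temperature with a limited excess of anhydride.

## Compound list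

1 | (S)-(+)-carvone, (5S)-2-methyl-5-(prop-1-en-2-yl)cyclohex-2-en-1-one | C=C(C)[C@H]1CC=C(C)C(=O)C1 | starting material
2 | (5S)-dihydrocarvone, (5S)-2-methyl-5-(prop-1-en-2-yl)cyclohexan-1-one, C2 epimers | C=C(C)[C@H]1CCC(C)C(=O)C1 | intermediate
3 | (S)-(−)-1-phenylethylamine | C[C@H](N)c1ccccc1 | starting material
4 | methyl vinyl ketone (but-3-en-2-one) | C=CC(C)=O | starting material
5 | N-[(S)-1-phenylethyl] ketimine of 2 (formed in situ) | C=C(C)[C@H]1CCC(C)C(=N[C@@H](C)c2ccccc2)C1 | intermediate
6 | N-[(S)-1-phenylethyl] ketimine of diketone 7, Michael adduct (formed in situ) | C=C(C)[C@H]1CC[C@](C)(CCC(C)=O)C(=N[C@@H](C)c2ccccc2)C1 | intermediate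
7 | (2R,5S)-2-methyl-2-(3-oxobutyl)-5-(prop-1-en-2-yl)cyclohexan-1-one | C=C(C)[C@H]1CC[C@](C)(CCC(C)=O)C(=O)C1 | intermediate
8 | cis-ketol, (4aR,7S)-8a-hydroxy-4a-methyl-7-(prop-1-en-2-yl)octahydronaphthalen-2(1H)-one, hydroxyl cis to the angular methyl (formed in situ) | C=C(C)[C@H]1CC[C@]2(C)CCC(=O)C[C@]2(O)C1 | intermediate
9 | (4aR,7S)-4a-methyl-7-(prop-1-en-2-yl)-4,4a,5,6,7,8-hexahydronaphthalen-2(3H)-one | C=C(C)[C@H]1CC[C@]2(C)CCC(=O)C=C2C1 | intermediate
10 | (3S,4aR,7S)-3-hydroxy-4a-methyl-7-(prop-1-en-2-yl)-4,4a,5,6,7,8-hexahydronaphthalen-2(3H)-one | C=C(C)[C@H]1CC[C@]2(C)C[C@H](O)C(=O)C=C2C1 | intermediate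
11 | (3S,4aR,7S)-3-[(tert-butyldiphenylsilyl)oxy]-4a-methyl-7-(prop-1-en-2-yl)-4,4a,5,6,7,8-hexahydronaphthalen-2(3H)-one | C=C(C)[C@H]1CC[C@]2(C)C[C@H](O[Si](c3ccccc3)(c4ccccc4)C(C)(C)C)C(=O)C=C2C1 | intermediate
12 | (3S,4aR,7S)-7-acetyl-3-[(tert-butyldiphenylsilyl)oxy]-4a-methyl-4,4a,5,6,7,8-hexahydronaphthalen-2(3H)-one | CC(=O)[C@H]1CC[C@]2(C)C[C@H](O[Si](c3ccccc3)(c4ccccc4)C(C)(C)C)C(=O)C=C2C1 | intermediate
13 | ethylene glycol | OCCO | starting material
14 | bis-dioxolane alkene: C6 and C1' ethylene ketals of 12 with the double bond at C8=C8a, 5α-OTBDPS, C1 arm β | CC1(OCCO1)[C@H]2CC[C@]3(C)C[C@H](O[Si](c5ccccc5)(c6ccccc6)C(C)(C)C)C4(OCCO4)CC3=C2 | intermediate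
15 | trans-iodo acetate: 8α-iodo-8aβ-acetoxy decalin, otherwise as 14 (formed in situ) | CC1(OCCO1)[C@H]2CC[C@]3(C)C[C@H](O[Si](c5ccccc5)(c6ccccc6)C(C)(C)C)C4(OCCO4)C[C@@]3(I)[C@H]2OC(C)=O | intermediate
16 | cis-hydroxy acetate: 8β-hydroxy-8aβ-acetoxy cis-decalin (formed in situ) | CC1(OCCO1)[C@H]2CC[C@]3(C)C[C@H](O[Si](c5ccccc5)(c6ccccc6)C(C)(C)C)C4(OCCO4)C[C@]3(O)[C@H]2OC(C)=O | intermediate
17 | cis-diol: 8β,8aβ-dihydroxy cis-decalin, C6 and C1' dioxolanes, 5α-OTBDPS, C1 arm β | CC1(OCCO1)[C@H]2CC[C@]3(C)C[C@H](O[Si](c5ccccc5)(c6ccccc6)C(C)(C)C)C4(OCCO4)C[C@]3(O)[C@H]2O | intermediate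
18 | hydroxy mesylate: 8β-hydroxy-8aβ-(methanesulfonyloxy) cis-decalin, otherwise as 17 | CC1(OCCO1)[C@H]2CC[C@]3(C)C[C@H](O[Si](c5ccccc5)(c6ccccc6)C(C)(C)C)C4(OCCO4)C[C@]3(O)[C@H]2OS(C)(=O)=O | intermediate
19 | trans-fused hydroazulen-8-one: 1β-(2-methyl-1,3-dioxolan-2-yl), 3aβ-methyl, 8aα-H, 5α-OTBDPS, C6 dioxolane | CC1(OCCO1)[C@H]2CC[C@]3(C)C[C@H](O[Si](c5ccccc5)(c6ccccc6)C(C)(C)C)C4(OCCO4)CC(=O)[C@@H]23 | intermediate
20 | C8 p-toluenesulfonylhydrazone of 19 | CC1(OCCO1)[C@H]2CC[C@]3(C)C[C@H](O[Si](c5ccccc5)(c6ccccc6)C(C)(C)C)C4(OCCO4)CC(=NNS(=O)(=O)c7ccc(C)cc7)[C@@H]23 | intermediate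
21 | 8-deoxo bis-dioxolane: trans-fused decahydroazulene, C8 methylene, otherwise as 19 | CC1(OCCO1)[C@H]2CC[C@]3(C)C[C@H](O[Si](c5ccccc5)(c6ccccc6)C(C)(C)C)C4(OCCO4)CC[C@@H]23 | intermediate
22 | methyl ketone: 1β-acetyl-3aβ-methyl-5α-[(tert-butyldiphenylsilyl)oxy]decahydroazulen-6-one 6-ethylene ketal, 8aα-H | CC(=O)[C@H]1CC[C@]2(C)C[C@H](O[Si](c3ccccc3)(c4ccccc4)C(C)(C)C)C5(OCCO5)CC[C@@H]12 | intermediate
23 | 5-bromo-2-methylpent-2-ene | CC(C)=CCCBr | starting material
24 | (S)-3-(2-bromoethyl)-2,2-dimethyloxirane | CC1(C)O[C@H]1CCBr | intermediate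
25 | (S)-5-bromo-2-methylpent-1-en-3-ol | C=C(C)[C@H](CCBr)O | intermediate
26 | (S)-[(5-bromo-2-methylpent-1-en-3-yl)oxy](tert-butyl)dimethylsilane | C=C(C)[C@H](CCBr)O[Si](C)(C)C(C)(C)C | intermediate
27 | (S)-{3-[(tert-butyldimethylsilyl)oxy]-4-methylpent-4-en-1-yl}magnesium bromide (formed in situ) | C=C(C)[C@H](CC[Mg]Br)O[Si](C)(C)C(C)(C)C | intermediate
28 | tertiary alcohol: ring as in 22, C1 bearing the (1'S,4'S) chain with 1'-OH and 4'-OTBS | C=C(C)[C@H](CC[C@](C)(O)[C@H]1CC[C@]2(C)C[C@H](O[Si](c3ccccc3)(c4ccccc4)C(C)(C)C)C5(OCCO5)CC[C@@H]12)O[Si](C)(C)C(C)(C)C | intermediate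
29 | keto diol: C6 ketone, 1'-OH, 4'-OH, 5α-OTBDPS | C=C(C)[C@H](CC[C@](C)(O)[C@H]1CC[C@]2(C)C[C@H](O[Si](c3ccccc3)(c4ccccc4)C(C)(C)C)C(=O)CC[C@@H]12)O | intermediate
30 | methylidene diol: C6=CH2, 1'-OH, 4'-OH, 5α-OTBDPS | C=C(C)[C@H](CC[C@](C)(O)[C@H]1CC[C@]2(C)C[C@H](O[Si](c3ccccc3)(c4ccccc4)C(C)(C)C)C(=C)CC[C@@H]12)O | intermediate
31 | triol: 5α,1',4'-trihydroxy, C6=CH2 | C=C(C)[C@H](CC[C@](C)(O)[C@H]1CC[C@]2(C)C[C@H](O)C(=C)CC[C@@H]12)O | intermediate
32 | CNP0151143.1, (1S,3aR,5S,8aS)-1-[(2S,5S)-5-(acetyloxy)-2-hydroxy-6-methylhept-6-en-2-yl]-3a-methyl-6-methylidenedecahydroazulen-5-yl acetate | C=C(C)[C@H](CC[C@](C)(O)[C@H]1CC[C@]2(C)C[C@H](OC(C)=O)C(=C)CC[C@@H]12)OC(C)=O | target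

## Step count and least certain steps

Total: 21 steps. Longest linear sequence: 18 steps (steps 1–13 and 17–21); the side-chain fragment takes 3 steps (14–16).

**Step 10 (key step).** The shift may run through the wrong chair–chair conformer, so that the C7 methylene migrates instead of C3a. The productive conformer must carry the quaternary dioxolanyl arm on C1 axial and syn to the C8 oxygen, and its preference rests on a balance of 1,3-diaxial interactions that cannot be guaranteed. Lewis-acid opening of a dioxolane and epimerisation at C8a are lesser risks. Fallback, from 18 back to 22, makes the arm small before the shift: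
- Selective hydrolysis of the arm dioxolane of 18 (PPTS, wet acetone) gives keto mesylate F1.
- Reduction of the acetyl group (NaBH4, MeOH, 0 °C) gives hydroxy mesylate F2 (either carbinol epimer). Its arm is a secondary carbon that can turn its hydrogen inward when axial, and its alkoxide can share aluminium with the C8 alkoxide.
- Et3Al then gives hydroxy hydroazulenone F3.
- Deoxygenation as in steps 11 and 12, through tosylhydrazone F4, gives carbinol F5.
- Dess–Martin oxidation of F5 gives 22.

**Step 8.** The iodonium ion may form on, and be opened from, the wrong face (the axial C6 ketal oxygen also hinders the α face), the tertiary iodide may eliminate, or the arm dioxolane may be lost in wet acetic acid. Fallback, from 14 back to 17, avoids acid and separates the events: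
- NBS in buffered aqueous dimethoxyethane gives the trans-diaxial bromohydrin F6 (8α-bromo-8aβ-ol).
- Boc2O and DMAP give tert-butyl carbonate F7.
- AgOTf with 2,6-di-tert-butylpyridine ionises the tertiary bromide with participation of the carbonate carbonyl from the methyl face and loss of isobutene, giving cyclic carbonate F8.
- K2CO3 in methanol releases 17.

**Step 11 (with 12).** Hydrazone formation at the hindered C8 carbonyl may be too slow without acid, and forcing it risks ketal exchange or epimerisation at C8a through the ene-hydrazine. Fallback, from 19 to 21, is a radical deoxygenation of the alcohol: NaBH4 gives alcohol F9; NaH, CS2 and MeI give xanthate F10; Bu3SnH and AIBN in hot toluene give 21 (Barton–McCombie).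

**Step 17.** Facial selectivity at the ketone may be low or opposite to the model, because the two ring substituents on C1 (C2 methylene and C8a methine) differ less than in better-studied cases; slow addition with competing enolisation is the second risk. Low selectivity would be handled by separating the C1' epimers. For reversed selectivity the fallback, from 22 to 28, inverts the order of the two carbon substituents:
- Haloform degradation of 22 (NaOBr, aqueous dioxane, 0 °C) gives acid F11.
- Carbodiimide coupling with N,O-dimethylhydroxylamine gives Weinreb amide F12.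
- Grignard reagent 27 gives chain ketone F13.
- MeMgBr with CeCl3 adds the methyl group; with the same facial preference this gives the opposite C1' configuration to direct chain addition, and so 28 if the model errs.

**Step 18.** The acid needed for the deactivated C6 dioxolane may ionise the allylic C4' oxygen or the tertiary alcohol (oxolane closure, dehydration, allylic transposition). Fallback, from 22 to 31, unmasks and methylenates C6 before the chain is present:
- NaBH4 gives carbinol F5.
- 1 M HCl in THF gives hydroxy ketone F14.
- Wittig methylenation gives methylidene carbinol F15.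
- Dess–Martin oxidation gives methylidene methyl ketone F16.
- Grignard reagent 27 with CeCl3 gives bis-silyl ether F17.
- Bu4NF removes both silyl groups to give 31.

## Further compounds

F1 | step 10 | keto mesylate: 18 with the arm dioxolane hydrolysed to acetyl | CC(=O)[C@H]1CC[C@]2(C)C[C@H](O[Si](c3ccccc3)(c4ccccc4)C(C)(C)C)C5(OCCO5)C[C@]2(O)[C@H]1OS(C)(=O)=O
F2 | step 10 | hydroxy mesylate: arm reduced to 1-hydroxyethyl (carbinol epimers) | CC(O)[C@H]1CC[C@]2(C)C[C@H](O[Si](c3ccccc3)(c4ccccc4)C(C)(C)C)C5(OCCO5)C[C@]2(O)[C@H]1OS(C)(=O)=O
F3 | step 10 | hydroxy hydroazulenone: trans-fused hydroazulen-8-one with 1β-(1-hydroxyethyl) arm | CC(O)[C@H]1CC[C@]2(C)C[C@H](O[Si](c3ccccc3)(c4ccccc4)C(C)(C)C)C5(OCCO5)CC(=O)[C@@H]12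
F4 | step 10 | C8 p-toluenesulfonylhydrazone of F3 | CC(O)[C@H]1CC[C@]2(C)C[C@H](O[Si](c3ccccc3)(c4ccccc4)C(C)(C)C)C5(OCCO5)CC(=NNS(=O)(=O)c6ccc(C)cc6)[C@@H]12
F5 | step 10 | carbinol: 22 with the acetyl group reduced to 1-hydroxyethyl | CC(O)[C@H]1CC[C@]2(C)C[C@H](O[Si](c3ccccc3)(c4ccccc4)C(C)(C)C)C5(OCCO5)CC[C@@H]12
F6 | step 8 | bromohydrin: 8α-bromo-8aβ-hydroxy decalin, otherwise as 14 | CC1(OCCO1)[C@H]2CC[C@]3(C)C[C@H](O[Si](c5ccccc5)(c6ccccc6)C(C)(C)C)C4(OCCO4)C[C@@]3(Br)[C@H]2O
F7 | step 8 | tert-butyl carbonate of F6 | CC1(OCCO1)[C@H]2CC[C@]3(C)C[C@H](O[Si](c5ccccc5)(c6ccccc6)C(C)(C)C)C4(OCCO4)C[C@@]3(Br)[C@H]2OC(=O)OC(C)(C)C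
F8 | step 8 | cyclic carbonate of diol 17 (8β,8aβ) | CC1(OCCO1)[C@H]2CC[C@]3(C)C[C@H](O[Si](c5ccccc5)(c6ccccc6)C(C)(C)C)C4(OCCO4)C[C@@]37OC(=O)O[C@@H]27
F9 | step 11 | C8 alcohol from 19 (epimers) | CC1(OCCO1)[C@H]2CC[C@]3(C)C[C@H](O[Si](c5ccccc5)(c6ccccc6)C(C)(C)C)C4(OCCO4)CC(O)[C@@H]23
F10 | step 11 | S-methyl xanthate of F9 | CC1(OCCO1)[C@H]2CC[C@]3(C)C[C@H](O[Si](c5ccccc5)(c6ccccc6)C(C)(C)C)C4(OCCO4)CC(OC(=S)SC)[C@@H]23
F11 | step 17 | C1 carboxylic acid from 22 | OC(=O)[C@H]1CC[C@]2(C)C[C@H](O[Si](c3ccccc3)(c4ccccc4)C(C)(C)C)C5(OCCO5)CC[C@@H]12
F12 | step 17 | N-methoxy-N-methylamide of F11 | CON(C)C(=O)[C@H]1CC[C@]2(C)C[C@H](O[Si](c3ccccc3)(c4ccccc4)C(C)(C)C)C5(OCCO5)CC[C@@H]12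
F13 | step 17 | chain ketone: C1–C(=O)–CH2CH2–CH(OTBS)–C(CH3)=CH2, 4'S | C=C(C)[C@H](CCC(=O)[C@H]1CC[C@]2(C)C[C@H](O[Si](c3ccccc3)(c4ccccc4)C(C)(C)C)C5(OCCO5)CC[C@@H]12)O[Si](C)(C)C(C)(C)C
F14 | step 18 | hydroxy ketone: F5 with the C6 dioxolane hydrolysed | CC(O)[C@H]1CC[C@]2(C)C[C@H](O[Si](c3ccccc3)(c4ccccc4)C(C)(C)C)C(=O)CC[C@@H]12
F15 | step 18 | methylidene carbinol: C6=CH2, arm 1-hydroxyethyl | CC(O)[C@H]1CC[C@]2(C)C[C@H](O[Si](c3ccccc3)(c4ccccc4)C(C)(C)C)C(=C)CC[C@@H]12
F16 | step 18 | methylidene methyl ketone: C6=CH2, 1β-acetyl | CC(=O)[C@H]1CC[C@]2(C)C[C@H](O[Si](c3ccccc3)(c4ccccc4)C(C)(C)C)C(=C)CC[C@@H]12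
F17 | step 18 | bis-silyl ether of 31: C6=CH2, 1'-OH, 4'-OTBS, 5α-OTBDPS | C=C(C)[C@H](CC[C@](C)(O)[C@H]1CC[C@]2(C)C[C@H](O[Si](c3ccccc3)(c4ccccc4)C(C)(C)C)C(=C)CC[C@@H]12)O[Si](C)(C)C(C)(C)C
A1 | alternative 1 | acetoxypyranone: 6-acetoxy-5-methyl-2H-pyran-3(6H)-one bearing at C2 the C1 carbon with its 3-methylbut-3-enyl tether and the protected chain (1'-OTES, 4'-OTBS) | C=C(C)[C@H](CC[C@](C)(O[Si](CC)(CC)CC)[C@@H](CCC(C)=C)C1OC(OC(C)=O)C(C)=CC1=O)O[Si](C)(C)C(C)(C)C
A2 | alternative 1 | oxygen-bridged tricyclic enone (C8 ketone, C6=C7, C5–O–C8a bridge) | C=C(C)[C@H](CC[C@](C)(O[Si](CC)(CC)CC)[C@H]1CC[C@]2(C)C[C@@H]3O[C@]12C(=O)C=C3C)O[Si](C)(C)C(C)(C)C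
A3 | alternative 2 | cis-divinylcyclopropane: 1-(silyloxyvinyl)-2-(2-methylcyclopent-1-enyl)cyclopropane with the dioxolane arm on the cyclopentene | CC1(OCCO1)[C@H]2CCC(C)=C2[C@@H]3C[C@@H]3C(=C)O[Si](C)(C)C(C)(C)C
A4 | alternative 2 | bicyclic diene with C5=C6 silyl enol ether and C8=C8a alkene | CC3(OCCO3)[C@H]1CC[C@]2(C)CC(O[Si](C)(C)C(C)(C)C)=CCC=C12
A5 | alternative 3 | methyl (5R)-5-(2,2-dimethoxyethyl)-5-methylcyclopent-1-ene-1-carboxylate | COC(=O)C1=CCC[C@]1(C)CC(OC)OC
A6 | alternative 3 | (S)-5-[(tert-butyldimethylsilyl)oxy]-6-methylhept-6-en-2-one | C=C(C)[C@H](CCC(C)=O)O[Si](C)(C)C(C)(C)C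
A7 | alternative 3 | cis-fused cyclopentane γ-lactone carrying C1, C1', C8a and C3a | C=C(C)[C@H](CC[C@]1(C)OC(=O)[C@H]2[C@@H]1CC[C@]2(C)CC(OC)OC)O[Si](C)(C)C(C)(C)C
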